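**Retrosynthetic overview** (locants are those of the target chain, C1 = CH3 of the CHCl end)
1. Last C–C bond: the C4–C5 ketone bond, by a Ni-catalysed decarboxylative acyl cross-electrophile coupling (the proposed new step) of redox-active ester 28 (C5–C13 with both furans, C6 and the 10E olefin) with the β-chloro-α-silyloxy thioester 14 (C1–C4); then desilylation.
2. C11–C12 by B-alkyl Suzuki coupling of the borane from vinylfuran 7 with (E)-vinyl iodide 25. 25 comes from (R)-citronellol (C6 bought) by ozonolysis, acetylide alkylation and Zr-catalysed carboalumination (sets 10E); the citronellol C1 is later lost as CO2.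
3. C2/C3 chlorohydrin from L-threonine: retentive chlorodeamination, cis-epoxide closure, HCl opening at the carbon remote from the carboxyl (one inversion at each centre).
4. Bis-furan from 3-furaldehyde by C5-lithiation/alkylation with 3-(bromomethyl)furan, then Wittig methylenation.
5. Rings: both furans are bought and no ring of the target is built; only a transient oxirane is made (step 4) and opened (step 5).

Assumption: the target is taken exactly as the given SMILES, i.e. (2S,3S,6R,10E)-2-chloro-13-[5-(furan-3-ylmethyl)furan-3-yl]-3-hydroxy-6,10-dimethyltridec-10-en-4-one; compounds 1, 2, 8 and 15 are bought.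

**Route**

Step 1
Reactants: 1 3-furaldehyde; 2 3-(bromomethyl)furan
Product: 6 5-(furan-3-ylmethyl)furan-3-carbaldehyde, via lithium α-morpholino alkoxide 3 (not isolated), via 5-lithiated alkoxide 4 (not isolated), via C5-alkylated alkoxide 5 (not isolated)
Conditions: morpholine, n-BuLi, THF, −78 °C; 1; s-BuLi, −78 °C, 7 h; 2, −78 °C → rt; H2O
Reagents that add atoms: none
Why: Directed lithiation: the aldehyde, masked in situ as the bulky lithium α-morpholino alkoxide, steers s-BuLi to the unhindered α-position C5, the 2-furyllithium is alkylated (SN2) by the furfuryl-type bromide, and water releases the aldehyde.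

Step 2
Reactants: 6 5-(furan-3-ylmethyl)furan-3-carbaldehyde
Product: 7 4-ethenyl-2-(furan-3-ylmethyl)furan
Conditions: Ph3PCH3Br, KOtBu, THF, 0 °C → rt
Reagents that add atoms: methyltriphenylphosphonium bromide, C[P+](c1ccccc1)(c1ccccc1)c1ccccc1.[Br-]
Why: Wittig methylenation of an aromatic aldehyde under non-acidic conditions that the furans tolerate.

Step 3
Reactants: 8 L-threonine
Product: 9 (2S,3R)-2-chloro-3-hydroxybutanoic acid
Conditions: NaNO2, 6 M HCl, −5 °C → rt
Reagents that add atoms: hydrochloric acid, Cl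
Why: Diazotisation/chlorodeamination of an α-amino acid proceeds with retention at C2 (double inversion through the α-lactone), so both threonine centres are carried over.

Step 4
Reactants: 9 (2S,3R)-2-chloro-3-hydroxybutanoic acid
Product: 10 potassium (2R,3R)-3-methyloxirane-2-carboxylate
Conditions: KOH (2 equiv), EtOH, 0 °C → rt
Reagents that add atoms: potassium hydroxide, [K+].[OH-]
Why: Intramolecular Williamson (SN2) closure inverts the chloride-bearing carbon and gives the cis-epoxide; this fixes the future C3–O configuration of the target.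

Step 5
Reactants: 10 potassium (2R,3R)-3-methyloxirane-2-carboxylate
Product: 11 (2S,3S)-3-chloro-2-hydroxybutanoic acid
Conditions: HCl (4 M in dioxane, 2.5 equiv), Et2O, 0 °C → rt
Reagents that add atoms: hydrogen chloride, Cl
Why: Acid-mediated SN2 epoxide opening by chloride at the methyl-bearing carbon remote from the electron-withdrawing carboxyl (inversion) sets the C–Cl centre (S) and leaves the C–OH centre (S), giving the threo chlorohydrin.

Step 6
Reactants: 11 (2S,3S)-3-chloro-2-hydroxybutanoic acid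
Product: 13 (2S,3S)-3-chloro-2-[(triethylsilyl)oxy]butanoic acid, via bis-silylated ester 12 (not isolated)
Conditions: TESCl (2.3 equiv), imidazole, DMF, 0 °C → rt; then THF/H2O, rt
Reagents that add atoms: chlorotriethylsilane, CC[Si](Cl)(CC)CC
Why: Exhaustive silylation followed by selective hydrolysis of the much more labile silyl ester leaves the secondary TES ether; no base strong enough for epimerisation or HCl loss is present.

Step 7
Reactants: 13 (2S,3S)-3-chloro-2-[(triethylsilyl)oxy]butanoic acid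
Product: 14 S-(pyridin-2-yl) (2S,3S)-3-chloro-2-[(triethylsilyl)oxy]butanethioate
Conditions: 2,2'-dipyridyl disulfide, PPh3, CH2Cl2, rt
Reagents that add atoms: 2,2'-dipyridyl disulfide, c1ccc(nc1)SSc1ccccn1
Why: Mukaiyama redox condensation gives the activated thioester under neutral conditions, so the α-stereocentre and the β-chloride are untouched.

Step 8
Reactants: 15 (R)-citronellol
Product: 16 (R)-tert-butyl[(3,7-dimethyloct-6-en-1-yl)oxy]dimethylsilane
Conditions: TBSCl, imidazole, CH2Cl2, rt
Reagents that add atoms: tert-butyldimethylsilyl chloride, CC(C)(C)[Si](C)(C)Cl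
Why: Standard silyl protection of the primary alcohol; the bought stereocentre becomes C6 of the target.

Step 9
Reactants: 16 (R)-tert-butyl[(3,7-dimethyloct-6-en-1-yl)oxy]dimethylsilane
Product: 18 (R)-6-[(tert-butyldimethylsilyl)oxy]-4-methylhexan-1-ol, via aldehyde 17 (not isolated)
Conditions: O3, CH2Cl2/MeOH, −78 °C; then NaBH4, −78 → 0 °C
Reagents that add atoms: ozone, [O-][O+]=O
Why: Ozonolysis of the only alkene with reductive (NaBH4) work-up gives the primary alcohol; the stereocentre is not involved.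

Step 10
Reactants: 18 (R)-6-[(tert-butyldimethylsilyl)oxy]-4-methylhexan-1-ol
Product: 19 (R)-tert-butyl[(6-iodo-3-methylhexyl)oxy]dimethylsilane
Conditions: I2, PPh3, imidazole, CH2Cl2, 0 °C → rt
Reagents that add atoms: iodine, II
Why: Appel iodination of a primary alcohol; the TBS ether is stable to these conditions.

Step 11
Reactants: 19 (R)-tert-butyl[(6-iodo-3-methylhexyl)oxy]dimethylsilane
Product: 20 (R)-tert-butyldimethyl[(3-methyloct-7-yn-1-yl)oxy]silane
Conditions: lithium acetylide–ethylenediamine complex, DMSO, 10 °C → rt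
Reagents that add atoms: lithium acetylide ethylenediamine complex, [Li]C#C.NCCN
Why: SN2 alkylation of acetylide by an unhindered primary iodide gives the terminal alkyne.

Step 12
Reactants: 20 (R)-tert-butyldimethyl[(3-methyloct-7-yn-1-yl)oxy]silane
Product: 22 (R,E)-tert-butyl[(8-iodo-3,7-dimethyloct-7-en-1-yl)oxy]dimethylsilane, via alkenyldimethylalane 21 (not isolated)
Conditions: Me3Al (3 equiv), Cp2ZrCl2 (0.5 equiv), CH2Cl2, 0 °C → rt; then I2, THF, −30 → 0 °C
Reagents that add atoms: trimethylaluminium, C[Al](C)C; iodine, II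
Why: Negishi Zr-catalysed carboalumination adds Me and Al syn with Me on the internal carbon, and iodinolysis with retention gives the (E)-vinyl iodide that defines the 10E olefin.

Step 13
Reactants: 22 (R,E)-tert-butyl[(8-iodo-3,7-dimethyloct-7-en-1-yl)oxy]dimethylsilane
Product: 23 (R,E)-8-iodo-3,7-dimethyloct-7-en-1-ol
Conditions: CSA (10 mol %), MeOH/CH2Cl2, rt
Reagents that add atoms: none
Why: Acid-catalysed methanolysis of a primary TBS ether; the vinyl iodide is acid-stable.

Step 14
Reactants: 23 (R,E)-8-iodo-3,7-dimethyloct-7-en-1-ol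
Product: 25 (R,E)-8-iodo-3,7-dimethyloct-7-enoic acid, via aldehyde 24 (not isolated)
Conditions: TEMPO (20 mol %), PhI(OAc)2 (2.2 equiv), MeCN/H2O, rt
Reagents that add atoms: water, O
Why: Oxoammonium (TEMPO/PhI(OAc)2) oxidation through the aldehyde hydrate gives the acid; it is done before the oxidation-sensitive furans are introduced.

Step 15
Reactants: 7 4-ethenyl-2-(furan-3-ylmethyl)furan; 25 (R,E)-8-iodo-3,7-dimethyloct-7-enoic acid
Product: 27 (R,E)-10-[5-(furan-3-ylmethyl)furan-3-yl]-3,7-dimethyldec-7-enoic acid, via B-alkyl-9-BBN 26 (not isolated)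
Conditions: 7 (1.5 equiv), 9-BBN, THF, 0 °C → rt; 3 M aq. NaOH; 25, PdCl2(dppf) (5 mol %), THF, 45 °C; then 1 M HCl to pH 3, 0 °C
Reagents that add atoms: none
Why: Anti-Markovnikov hydroboration of the vinyl group and B-alkyl Suzuki–Miyaura coupling with the vinyl iodide (retention of E geometry) form C11–C12; the acid is a spectator carboxylate.

Step 16
Reactants: 27 (R,E)-10-[5-(furan-3-ylmethyl)furan-3-yl]-3,7-dimethyldec-7-enoic acid
Product: 28 1,3-dioxoisoindolin-2-yl (R,E)-10-[5-(furan-3-ylmethyl)furan-3-yl]-3,7-dimethyldec-7-enoate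
Conditions: N-hydroxyphthalimide, DIC, DMAP (cat.), CH2Cl2, rt
Reagents that add atoms: N-hydroxyphthalimide, ON1C(=O)c2ccccc2C1=O
Why: Carbodiimide (Steglich-type) esterification gives the redox-active ester under neutral conditions.

Step 17
Reactants: 28 1,3-dioxoisoindolin-2-yl (R,E)-10-[5-(furan-3-ylmethyl)furan-3-yl]-3,7-dimethyldec-7-enoate; 14 S-(pyridin-2-yl) (2S,3S)-3-chloro-2-[(triethylsilyl)oxy]butanethioate
Product: 29 (2S,3S,6R,E)-2-chloro-13-[5-(furan-3-ylmethyl)furan-3-yl]-6,10-dimethyl-3-[(triethylsilyl)oxy]tridec-10-en-4-one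
Conditions: NiCl2·dme (10 mol %), 4,4'-di-tert-butyl-2,2'-bipyridine (12 mol %), Zn dust (2 equiv), 14 (1.3 equiv), THF/DMA, 0 °C → rt
Reagents that add atoms: none
Why: Proposed new method: a decarboxylative acyl cross-electrophile coupling with a stereodefined α-silyloxy-β-chloro acyl donor, a substrate class on which this reactivity has not been shown; (bipyridine)Ni(0) inserts into the acyl C–S bond far faster than into the unactivated secondary C–Cl bond, single-electron reduction of 28 releases CO2, phthalimide anion and the primary C5 radical (capture by nickel outruns 6-exo cyclisation onto the trisubstituted olefin), radical capture by acyl-Ni(II) and reductive elimination from Ni(III) form the C4–C5 ketone bond, and because the medium is base-free and neither C2, C3 nor C6 is a radical or enolate site all three centres are retained; the closest known reaction type is the Ni-catalysed reductive ketone synthesis from N-hydroxyphthalimide esters and simple 2-pyridyl thioesters.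

Step 18
Reactants: 29 (2S,3S,6R,E)-2-chloro-13-[5-(furan-3-ylmethyl)furan-3-yl]-6,10-dimethyl-3-[(triethylsilyl)oxy]tridec-10-en-4-one
Product: 30 (2S,3S,6R,E)-2-chloro-13-[5-(furan-3-ylmethyl)furan-3-yl]-3-hydroxy-6,10-dimethyltridec-10-en-4-one
Conditions: HF·pyridine, pyridine, THF, 0 °C
Reagents that add atoms: none
Why: Fluoride-mediated desilylation of a TES ether under buffered, weakly acidic conditions avoids the base-induced HCl loss of the β-chloro ketone and spares the furans.

**Compound list**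
1 | 3-furaldehyde | O=Cc1ccoc1 | starting material
2 | 3-(bromomethyl)furan | BrCc1ccoc1 | starting material
3 | lithium furan-3-yl(morpholin-4-yl)methanolate | [Li]OC(N1CCOCC1)c1ccoc1 | intermediate
4 | lithium (5-lithiofuran-3-yl)(morpholin-4-yl)methanolate | [Li]OC(N1CCOCC1)c1coc([Li])c1 | intermediate
5 | lithium [5-(furan-3-ylmethyl)furan-3-yl](morpholin-4-yl)methanolate | [Li]OC(N1CCOCC1)c1coc(Cc2ccoc2)c1 | intermediate
6 | 5-(furan-3-ylmethyl)furan-3-carbaldehyde | O=Cc1coc(Cc2ccoc2)c1 | intermediate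
7 | 4-ethenyl-2-(furan-3-ylmethyl)furan | C=Cc1coc(Cc2ccoc2)c1 | intermediate
8 | L-threonine, (2S,3R)-2-amino-3-hydroxybutanoic acid | C[C@@H](O)[C@H](N)C(=O)O | starting material
9 | (2S,3R)-2-chloro-3-hydroxybutanoic acid | C[C@@H](O)[C@H](Cl)C(=O)O | intermediate
10 | potassium (2R,3R)-3-methyloxirane-2-carboxylate (cis-epoxide) | C[C@H]1O[C@H]1C(=O)[O-].[K+] | intermediate
11 | (2S,3S)-3-chloro-2-hydroxybutanoic acid | OC(=O)[C@H](O)[C@H](C)Cl | intermediate
12 | triethylsilyl (2S,3S)-3-chloro-2-[(triethylsilyl)oxy]butanoate | CC[Si](CC)(CC)OC(=O)[C@H](O[Si](CC)(CC)CC)[C@H](C)Cl | intermediate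
13 | (2S,3S)-3-chloro-2-[(triethylsilyl)oxy]butanoic acid | OC(=O)[C@H](O[Si](CC)(CC)CC)[C@H](C)Cl | intermediate
14 | S-(pyridin-2-yl) (2S,3S)-3-chloro-2-[(triethylsilyl)oxy]butanethioate | O=C(Sc1ccccn1)[C@H](O[Si](CC)(CC)CC)[C@H](C)Cl | intermediate
15 | (R)-citronellol, (R)-3,7-dimethyloct-6-en-1-ol | CC(C)=CCC[C@@H](C)CCO | starting material
16 | (R)-tert-butyl[(3,7-dimethyloct-6-en-1-yl)oxy]dimethylsilane | CC(C)=CCC[C@@H](C)CCO[Si](C)(C)C(C)(C)C | intermediate
17 | (R)-6-[(tert-butyldimethylsilyl)oxy]-4-methylhexanal | O=CCC[C@@H](C)CCO[Si](C)(C)C(C)(C)C | intermediate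
18 | (R)-6-[(tert-butyldimethylsilyl)oxy]-4-methylhexan-1-ol | OCCC[C@@H](C)CCO[Si](C)(C)C(C)(C)C | intermediate
19 | (R)-tert-butyl[(6-iodo-3-methylhexyl)oxy]dimethylsilane | ICCC[C@@H](C)CCO[Si](C)(C)C(C)(C)C | intermediate
20 | (R)-tert-butyldimethyl[(3-methyloct-7-yn-1-yl)oxy]silane | C#CCCC[C@@H](C)CCO[Si](C)(C)C(C)(C)C | intermediate
21 | (R,E)-[8-[(tert-butyldimethylsilyl)oxy]-2,6-dimethyloct-1-en-1-yl]dimethylalane | C/C(=C\[Al](C)C)CCC[C@@H](C)CCO[Si](C)(C)C(C)(C)C | intermediate
22 | (R,E)-tert-butyl[(8-iodo-3,7-dimethyloct-7-en-1-yl)oxy]dimethylsilane | C/C(=C\I)CCC[C@@H](C)CCO[Si](C)(C)C(C)(C)C | intermediate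
23 | (R,E)-8-iodo-3,7-dimethyloct-7-en-1-ol | C/C(=C\I)CCC[C@@H](C)CCO | intermediate
24 | (R,E)-8-iodo-3,7-dimethyloct-7-enal | C/C(=C\I)CCC[C@@H](C)CC=O | intermediate
25 | (R,E)-8-iodo-3,7-dimethyloct-7-enoic acid | C/C(=C\I)CCC[C@@H](C)CC(=O)O | intermediate
26 | 9-{2-[5-(furan-3-ylmethyl)furan-3-yl]ethyl}-9-borabicyclo[3.3.1]nonane | C(Cc1coc(Cc2ccoc2)c1)B1C2CCCC1CCC2 | intermediate
27 | (R,E)-10-[5-(furan-3-ylmethyl)furan-3-yl]-3,7-dimethyldec-7-enoic acid | C/C(=C\CCc1coc(Cc2ccoc2)c1)CCC[C@@H](C)CC(=O)O | intermediate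
28 | 1,3-dioxoisoindolin-2-yl (R,E)-10-[5-(furan-3-ylmethyl)furan-3-yl]-3,7-dimethyldec-7-enoate | C/C(=C\CCc1coc(Cc2ccoc2)c1)CCC[C@@H](C)CC(=O)ON1C(=O)c2ccccc2C1=O | intermediate
29 | (2S,3S,6R,E)-2-chloro-13-[5-(furan-3-ylmethyl)furan-3-yl]-6,10-dimethyl-3-[(triethylsilyl)oxy]tridec-10-en-4-one | C/C(=C\CCc1coc(Cc2ccoc2)c1)CCC[C@@H](C)CC(=O)[C@H](O[Si](CC)(CC)CC)[C@H](C)Cl | intermediate
30 | (2S,3S,6R,E)-2-chloro-13-[5-(furan-3-ylmethyl)furan-3-yl]-3-hydroxy-6,10-dimethyltridec-10-en-4-one (CNP0209639.1) | C/C(=C\CCc1coc(Cc2ccoc2)c1)CCC[C@@H](C)CC(=O)[C@H](O)[C@H](C)Cl | target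

**Summary**
Total step count: 18.
Longest linear sequence: 11 steps (steps 8–18, from (R)-citronellol 15). The side branches are steps 1–2 and steps 3–7.

**Three steps most likely to fail, each with a fallback**

Step 17 (the proposed new coupling). The risks are decarbonylation of the acyl-nickel followed by β-chloride loss, HCl elimination from the product by zinc thiolate, and homocoupling. The fallback uses known chemistry only; it sets out from acid 27 and comes back at 29. Acid 27 is coupled with N-hydroxypyridine-2-thione (DCC, CH2Cl2, dark) to the Barton ester 2-thioxopyridin-1(2H)-yl (R,E)-10-[5-(furan-3-ylmethyl)furan-3-yl]-3,7-dimethyldec-7-enoate F1. Photolysis with iodoform in benzene (W lamp) gives the nor-iodide 2-(furan-3-ylmethyl)-4-[(3E,8R)-9-iodo-4,8-dimethylnon-3-en-1-yl]furan F2 by Barton decarboxylative iodination. Zinc insertion (Zn dust, LiCl, THF, 40 °C) gives the alkylzinc iodide [(2R,6E)-9-[5-(furan-3-ylmethyl)furan-3-yl]-2,6-dimethylnon-6-en-1-yl]zinc iodide F3. Fukuyama coupling of F3 (PdCl2(PPh3)2, toluene/THF, rt) with S-ethyl (2S,3S)-3-chloro-2-[(triethylsilyl)oxy]butanethioate F4, made from acid 13 with EtSH, DCC and cat. DMAP, gives 29.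

Step 1 (C5-lithiation and alkylation). The risks are incomplete or C2-lithiation and poor alkylation by the labile bromide 2. The fallback sets out from 1 (and uses 2) and comes back at 6, replacing directed lithiation by sterically controlled C–H borylation and cross-coupling. Aldehyde 1 is protected (ethylene glycol, PPTS, benzene, Dean–Stark) as 2-(furan-3-yl)-1,3-dioxolane F5. Ir-catalysed C–H borylation ([Ir(OMe)(cod)]2, dtbpy, B2pin2, hexane, rt) at the unhindered α-position gives 2-[4-(1,3-dioxolan-2-yl)furan-2-yl]-4,4,5,5-tetramethyl-1,3,2-dioxaborolane F6. Suzuki–Miyaura coupling with 2 (Pd(PPh3)4, K2CO3, DME/H2O) gives 2-[5-(furan-3-ylmethyl)furan-3-yl]-1,3-dioxolane F7, and PPTS in wet acetone releases 6.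

Step 5 (regiochemistry of the epoxide opening). The risk is attack of chloride at the carboxyl-bearing carbon or hydrolysis to the diol. The fallback sets out from 10 and comes back at 11; it moves the opening to the alcohol oxidation level, where titanium alkoxide chelation directs chloride to C3, and then re-oxidises. Salt 10 is alkylated (BnBr, DMF) to benzyl (2R,3R)-3-methyloxirane-2-carboxylate F8. NaBH4 in EtOH at 0 °C gives [(2S,3R)-3-methyloxiran-2-yl]methanol F9. ClTi(OiPr)3 in CH2Cl2 at 0 °C opens it at C3 with inversion to (2S,3S)-3-chlorobutane-1,2-diol F10. Primary-selective oxidation (TEMPO cat., NaOCl cat., NaClO2, MeCN/pH 6.7 buffer) gives 11.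

**Further compounds**
F1 | step 17 | 2-thioxopyridin-1(2H)-yl (R,E)-10-[5-(furan-3-ylmethyl)furan-3-yl]-3,7-dimethyldec-7-enoate | C/C(=C\CCc1coc(Cc2ccoc2)c1)CCC[C@@H](C)CC(=O)On1ccccc1=S
F2 | step 17 | 2-(furan-3-ylmethyl)-4-[(3E,8R)-9-iodo-4,8-dimethylnon-3-en-1-yl]furan | C/C(=C\CCc1coc(Cc2ccoc2)c1)CCC[C@@H](C)CI
F3 | step 17 | [(2R,6E)-9-[5-(furan-3-ylmethyl)furan-3-yl]-2,6-dimethylnon-6-en-1-yl]zinc iodide | C/C(=C\CCc1coc(Cc2ccoc2)c1)CCC[C@@H](C)C[Zn]I
F4 | step 17 | S-ethyl (2S,3S)-3-chloro-2-[(triethylsilyl)oxy]butanethioate | CCSC(=O)[C@H](O[Si](CC)(CC)CC)[C@H](C)Cl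
F5 | step 1 | 2-(furan-3-yl)-1,3-dioxolane | C1COC(O1)c1ccoc1
F6 | step 1 | 2-[4-(1,3-dioxolan-2-yl)furan-2-yl]-4,4,5,5-tetramethyl-1,3,2-dioxaborolane | CC1(C)OB(OC1(C)C)c1cc(co1)C1OCCO1
F7 | step 1 | 2-[5-(furan-3-ylmethyl)furan-3-yl]-1,3-dioxolane | C1COC(O1)c1coc(Cc2ccoc2)c1
F8 | step 5 | benzyl (2R,3R)-3-methyloxirane-2-carboxylate | C[C@H]1O[C@H]1C(=O)OCc1ccccc1
F9 | step 5 | [(2S,3R)-3-methyloxiran-2-yl]methanol | C[C@H]1O[C@H]1CO
F10 | step 5 | (2S,3S)-3-chlorobutane-1,2-diol | OC[C@H](O)[C@H](C)Cl
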